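**Retrosynthetic overview**
1. Feature: ring B (C5–C10), with its C7=C8 alkene, C17 on C8 and the C5–H centre next to the gem-dimethyl carbon C4, has the carbon pattern of (R)-carvone. The isopropenyl group is C4/C18/C19 and the carvone stereocentre is C5.
2. Ring order: ring B is bought. Ring A is closed second, at C3–C4, by iron-hydride HAT to the isopropenyl group and 6-endo radical addition to a vinyl ketone (C1–C3) on quaternary C10.
3. C10 is built beforehand by α′-methylation (C20), an acrolein aldol anti to isopropenyl, and oxidation. After ring closure C1=O is removed by reduction and Barton–McCombie deoxygenation.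
4. C9–C11 disconnection: an alkyllithium from methyl hydrogen (R)-3-methylglutarate (brings C13) adds to C9=O. Oxidative 1,3-transposition, Li/NH3 (sets C9–H) with triflate trapping, and triflate reduction return the C7=C8 alkene.
5. Endgame: SeO2 oxidation of C17, desilylation at O15, double acetylation.

Key step: step 4

Remark on the chemistry: labdane numbering is used for all compounds, including the monocyclic ones. The aldol carbinol carbon and C9 of the tertiary allylic alcohol are expected as epimer mixtures and are erased one step later, so they are left open in the SMILES.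

Step 1
Reactants: 1 (R)-(−)-carvone
Product: 3 (5R,6S)-6-methylcarvone (methyl trans to isopropenyl; minor cis epimer carried along), via carvone lithium dienolate 2 (not isolated)
Conditions: LiN(i-Pr)2 (1.1 equiv), THF, −78 °C; MeI, −78 → 0 °C
Reagents that add atoms: methyl iodide, CI
Why: Kinetic deprotonation by the hindered amide occurs at the α′ CH2 (future C10) and the cross-conjugated dienolate 2 is C-methylated by SN2 enolate alkylation mainly anti to the neighbouring isopropenyl group; the new centre becomes planar again in step 2, so both epimers are usable.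

Step 2
Reactants: 3 (5R,6S)-6-methylcarvone; 4 acrolein
Product: 6 6-(1-hydroxyallyl)-6-methylcarvone (hydroxyallyl arm trans to isopropenyl; carbinol epimers), via tetrasubstituted lithium enolate 5 (not isolated)
Conditions: LiN(i-Pr)2 (1.15 equiv), THF, −78 → −10 °C; freshly distilled acrolein, −78 °C; AcOH/THF quench at −78 °C
Reagents that add atoms: none
Why: The remaining α′ hydrogen is removed to give enolate 5, in which allylic strain with the C10 methyl group pushes the C5 isopropenyl group pseudoaxial, so the lithium aldol addition to the aldehyde carbon of acrolein takes place on the opposite ring face and sets quaternary C10 with the three-carbon arm trans and the methyl group cis to isopropenyl; the cold acidic quench forestalls retro-aldol cleavage.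

Step 3
Reactants: 6 6-(1-hydroxyallyl)-6-methylcarvone
Product: 7 (5S,6R)-6-acryloyl-6-methylcarvone (acryloyl trans to isopropenyl)
Conditions: Dess–Martin periodinane, CH2Cl2, 0 °C → rt; used promptly
Reagents that add atoms: none
Why: The Dess–Martin oxidation turns the secondary allylic alcohol into the vinyl ketone under neutral, non-nucleophilic conditions, which spares the retro-aldol-prone β-hydroxy ketone 6 and the non-enolisable 1,3-diketone and Michael acceptor of 7, and it removes the undefined carbinol centre.

Step 4
Reactants: 7 (5S,6R)-6-acryloyl-6-methylcarvone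
Product: 8 trans-fused 4,4,8,10-tetramethyl-Δ7-octalin-1,9-dione (H-5 α; CH3-10 β)
Conditions: Fe(acac)3 (0.3 equiv), PhSiH3 (2.5 equiv, slow addition), degassed EtOH (0.01 M), rt → 50 °C
Reagents that add atoms: none
Why: Fe(acac)3 and PhSiH3 in EtOH form an iron hydride that transfers a hydrogen atom to the CH2 terminus of the electron-rich 1,1-disubstituted isopropenyl alkene of 7, giving the nucleophilic tertiary C4 radical. This radical adds to the unsubstituted terminal carbon C3 of the vinyl ketone, forms C3–C4 and closes ring A in the 6-endo-trig mode, because C3 is the polarity-matched and unhindered acceptor site and the 5-exo alternative at C2 would leave an unstabilised primary radical. The α-keto radical at C2 is then reduced by divalent iron to the enolate and protonated by EtOH, so the net change is the uptake of two hydrogen atoms. The closest known reaction type is the iron- or manganese-hydride reductive olefin–enone coupling, a HAT-initiated Giese cyclisation. No stereocentre is created, since C4 becomes the gem-dimethyl carbon and C2 a CH2 group, and the trans ring fusion follows from the trans-diequatorial placement of the two arms on C5 and C10 fixed in step 2. The step needs HAT to the isopropenyl group in preference to the ring B enone and the vinyl ketone, which is secured by alkene electronics and substitution, supported by high dilution and slow silane addition.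

Step 5
Reactants: 8 trans-fused 4,4,8,10-tetramethyl-Δ7-octalin-1,9-dione
Product: 9 1β-hydroxy-4,4,8,10-tetramethyl-Δ7-octalin-9-one
Conditions: NaBH4 (0.35 equiv), MeOH/CH2Cl2 1:1, −78 → −40 °C
Reagents that add atoms: none
Why: Chemoselective borohydride reduction: the saturated C1 ketone is more electrophilic than the conjugated C9 carbonyl, which is flanked by quaternary C10 and methyl-bearing C8, and axial hydride delivery from the α face, away from the axial C10 methyl group, should give the equatorial 1β-alcohol, a centre that is deleted in step 7.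

Step 6
Reactants: 9 1β-hydroxy-4,4,8,10-tetramethyl-Δ7-octalin-9-one
Product: 10 O-(9-oxo-4,4,8,10-tetramethyl-Δ7-octalin-1β-yl) 1H-imidazole-1-carbothioate
Conditions: 1,1′-thiocarbonyldiimidazole (2 equiv), DMAP (cat.), ClCH2CH2Cl, 80 °C
Reagents that add atoms: 1,1′-thiocarbonyldiimidazole, S=C(n1ccnc1)n1ccnc1
Why: Thioacylation of the hindered secondary alcohol with a neutral acyl-transfer reagent (first stage of the Barton–McCombie deoxygenation) avoids the free alkoxide that NaH/CS2/MeI would generate and that could cleave the β-hydroxy ketone by a retro-aldol reaction.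

Step 7
Reactants: 10 O-(9-oxo-4,4,8,10-tetramethyl-Δ7-octalin-1β-yl) 1H-imidazole-1-carbothioate
Product: 11 (4aS,8aS)-2,5,5,8a-tetramethyl-4a,5,6,7,8,8a-hexahydronaphthalen-1(4H)-one (Δ7-octalin-9-one in labdane numbering)
Conditions: Bu3SnH (1.5 equiv), AIBN (cat.), toluene, 90 °C
Reagents that add atoms: none
Why: Barton–McCombie deoxygenation: the stannyl radical adds to the C=S group, the C1–O bond fragments and the secondary C1 radical abstracts hydrogen from Bu3SnH, while the trisubstituted enone is far less reactive towards stannyl radicals than the thiocarbonyl group and a 1,2-acyl shift of the C1 radical would have to pass through a strained ring-fused cyclopropyloxy radical.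

Step 8
Reactants: 12 methyl hydrogen (R)-3-methylglutarate
Product: 13 methyl (R)-5-hydroxy-3-methylpentanoate
Conditions: BH3·SMe2 (1.1 equiv), THF, −10 °C → rt; MeOH
Reagents that add atoms: none
Why: Borane reduces the free carboxylic acid through its acyloxyborane much faster than the methyl ester (chemoselective borane reduction of a half-ester), so the acid arm becomes C14–C15 and the stereocentre, the future C13, is not touched.

Step 9
Reactants: 13 methyl (R)-5-hydroxy-3-methylpentanoate
Product: 14 methyl (R)-5-(tert-butyldimethylsilyloxy)-3-methylpentanoate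
Conditions: TBSCl, imidazole, DMF, 0 °C → rt
Reagents that add atoms: tert-butyldimethylsilyl chloride, CC(C)(C)[Si](C)(C)Cl
Why: Standard silylation of the primary alcohol, carried out at once so that the δ-hydroxy ester does not lactonise; the silyl ether tolerates the alkyllithium, chromium, Li/NH3, palladium and selenium steps that follow.

Step 10
Reactants: 14 methyl (R)-5-(tert-butyldimethylsilyloxy)-3-methylpentanoate
Product: 15 (S)-5-(tert-butyldimethylsilyloxy)-3-methylpentan-1-ol
Conditions: LiAlH4, Et2O, 0 °C; aqueous work-up
Reagents that add atoms: none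
Why: Hydride reduction of the methyl ester to the primary alcohol (C11), under which the silyl ether and the remote stereocentre are inert.

Step 11
Reactants: 15 (S)-5-(tert-butyldimethylsilyloxy)-3-methylpentan-1-ol
Product: 16 (R)-tert-butyl[(5-iodo-3-methylpentyl)oxy]dimethylsilane
Conditions: I2, PPh3, imidazole, CH2Cl2, 0 °C → rt
Reagents that add atoms: iodine, II
Why: Appel-type iodination (PPh3/I2/imidazole) replaces the activated primary hydroxyl group by iodide in an SN2 step at C11, far from the stereocentre.

Step 12
Reactants: 16 (R)-tert-butyl[(5-iodo-3-methylpentyl)oxy]dimethylsilane; 11 (4aS,8aS)-2,5,5,8a-tetramethyl-4a,5,6,7,8,8a-hexahydronaphthalen-1(4H)-one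
Product: 18 (13S)-15-(tert-butyldimethylsilyloxy)labd-7-en-9-ol (C9 epimers), via side-chain alkyllithium 17 (not isolated)
Conditions: 16 (1.5 equiv), t-BuLi (2 equiv per iodide), pentane/Et2O 3:2, −78 °C; then 11 in Et2O, −78 → 0 °C; H2O
Reagents that add atoms: none
Why: Lithium–iodine exchange with two equivalents of t-BuLi gives the primary alkyllithium 17, which adds 1,2 to the enone because a hard, unhindered alkyllithium prefers the carbonyl carbon and C10 carries no α-hydrogen; the configuration of the new C9 carbinol centre is irrelevant, as it is lost in step 13.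

Step 13
Reactants: 18 (13S)-15-(tert-butyldimethylsilyloxy)labd-7-en-9-ol
Product: 19 (13S)-15-(tert-butyldimethylsilyloxy)labd-8-en-7-one
Conditions: pyridinium chlorochromate (3 equiv), 4 Å molecular sieves, CH2Cl2, rt
Reagents that add atoms: pyridinium chlorochromate, [O-][Cr](=O)(=O)Cl.c1cc[nH+]cc1
Why: Babler–Dauben oxidative transposition: the tertiary allylic chromate ester undergoes a [3,3]-shift from C9 to C7 and the resulting secondary chromate is oxidised to the ketone, which gives the tetrasubstituted 8-en-7-one and places the oxygen where the C7=C8 alkene can be regenerated.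

Step 14
Reactants: 19 (13S)-15-(tert-butyldimethylsilyloxy)labd-8-en-7-one
Product: 21 (13S)-15-(tert-butyldimethylsilyloxy)labd-7-en-7-yl trifluoromethanesulfonate (H-9 α), via lithium C7 enolate 20 (not isolated)
Conditions: Li (2.5 equiv), t-BuOH (1.0 equiv), NH3(l)/THF, −78 → −33 °C; isoprene; NH3 evaporated; PhNTf2 (1.5 equiv), THF, 0 °C → rt
Reagents that add atoms: N-phenylbis(trifluoromethanesulfonimide), O=S(=O)(N(c1ccccc1)S(=O)(=O)C(F)(F)F)C(F)(F)F
Why: Dissolving-metal enone reduction with regiospecific enolate trapping: two electrons and one proton convert the enone into the C7–C8 enolate 20, C9 being protonated axially from the α face so that the side chain becomes equatorial (β, the more stable arrangement on the rigid trans-decalin chair), and O-sulfonylation with PhNTf2 fixes the enolate double bond as the enol triflate.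

Step 15
Reactants: 21 (13S)-15-(tert-butyldimethylsilyloxy)labd-7-en-7-yl trifluoromethanesulfonate
Product: 22 (13S)-15-(tert-butyldimethylsilyloxy)labd-7-ene
Conditions: Pd(OAc)2 (5 mol %), PPh3 (15 mol %), HCO2H (3 equiv), n-Bu3N (4 equiv), DMF, 60 °C
Reagents that add atoms: none
Why: Palladium-catalysed formate reduction of an enol triflate: oxidative addition of zerovalent palladium into the C7–O bond, formate exchange, decarboxylation and reductive elimination replace OTf by H without moving the alkene or touching C9.

Step 16
Reactants: 22 (13S)-15-(tert-butyldimethylsilyloxy)labd-7-ene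
Product: 24 (13S)-15-(tert-butyldimethylsilyloxy)labd-7-en-17-ol, via labd-7-en-17-al silyl ether 23 (not isolated)
Conditions: SeO2 (0.5 equiv), t-BuOOH (3 equiv, decane), CH2Cl2, 0 °C → rt; crude product: NaBH4, MeOH, 0 °C
Reagents that add atoms: selenium dioxide, O=[Se]=O (oxygen carrier); tert-butyl hydroperoxide, CC(C)(C)OO (terminal oxygen source)
Why: Riley allylic oxidation: the ene reaction places selenium on the less substituted C7 and takes a hydrogen from a carbon on C8, where the methyl group C17 is preferred to the hindered methine C9–H, and the [2,3]-shift delivers oxygen to C17 with the alkene back at C7=C8; the part oxidised further to enal 23 is returned to the alcohol by 1,2-reduction with NaBH4.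

Step 17
Reactants: 24 (13S)-15-(tert-butyldimethylsilyloxy)labd-7-en-17-ol
Product: 25 (13S)-labd-7-ene-15,17-diol
Conditions: Bu4NF, THF, rt
Reagents that add atoms: none
Why: Fluoride-induced desilylation, driven by the strong Si–F bond, frees the C15 alcohol without affecting the allylic alcohol or the alkene.

Step 18
Reactants: 25 (13S)-labd-7-ene-15,17-diol
Product: 26 (13S)-labd-7-ene-15,17-diyl diacetate (CNP0294037.1)
Conditions: Ac2O, pyridine, DMAP (cat.), CH2Cl2, rt
Reagents that add atoms: acetic anhydride, CC(=O)OC(C)=O
Why: DMAP-catalysed acylation of both unhindered primary alcohols (C15 and allylic C17) gives the diacetate with no change at any stereocentre.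

**Compound list**
1 | (R)-(−)-carvone | CC1=CC[C@H](CC1=O)C(C)=C | starting material
2 | carvone lithium dienolate (cross-conjugated, C9–O, C9=C10) | [Li+].CC1=CC[C@H](C=C1[O-])C(C)=C | intermediate
3 | (5R,6S)-2,6-dimethyl-5-(prop-1-en-2-yl)cyclohex-2-en-1-one (trans-6-methylcarvone) | CC1=CC[C@H]([C@H](C)C1=O)C(C)=C | intermediate
4 | acrolein | C=CC=O | starting material
5 | tetrasubstituted lithium enolate of 6-methylcarvone | [Li+].CC1=CC[C@H](C(C)=C1[O-])C(C)=C | intermediate
6 | 6-(1-hydroxyprop-2-en-1-yl)-6-methylcarvone, arm trans to isopropenyl, carbinol epimers | C=CC(O)[C@]1(C)C(=O)C(C)=CC[C@H]1C(C)=C | intermediate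
7 | (5S,6R)-6-acryloyl-2,6-dimethyl-5-(prop-1-en-2-yl)cyclohex-2-en-1-one | C=CC(=O)[C@]1(C)C(=O)C(C)=CC[C@H]1C(C)=C | intermediate
8 | trans-fused 4,4,8,10-tetramethyl-Δ7-octalin-1,9-dione (H-5 α, CH3-10 β) | O=C1C(C)=CC[C@H]2C(C)(C)CCC(=O)[C@]12C | intermediate
9 | 1β-hydroxy-4,4,8,10-tetramethyl-Δ7-octalin-9-one | O=C1C(C)=CC[C@H]2C(C)(C)CC[C@@H](O)[C@]12C | intermediate
10 | 1β-(imidazol-1-ylthiocarbonyloxy)-4,4,8,10-tetramethyl-Δ7-octalin-9-one | O=C1C(C)=CC[C@H]2C(C)(C)CC[C@@H](OC(=S)n3ccnc3)[C@]12C | intermediate
11 | (4aS,8aS)-2,5,5,8a-tetramethyl-4a,5,6,7,8,8a-hexahydronaphthalen-1(4H)-one | O=C1C(C)=CC[C@H]2C(C)(C)CCC[C@]12C | intermediate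
12 | methyl hydrogen (R)-3-methylglutarate | C[C@H](CC(=O)O)CC(=O)OC | starting material
13 | methyl (R)-5-hydroxy-3-methylpentanoate | C[C@H](CCO)CC(=O)OC | intermediate
14 | methyl (R)-5-(tert-butyldimethylsilyloxy)-3-methylpentanoate | C[C@H](CCO[Si](C)(C)C(C)(C)C)CC(=O)OC | intermediate
15 | (S)-5-(tert-butyldimethylsilyloxy)-3-methylpentan-1-ol | C[C@H](CCO[Si](C)(C)C(C)(C)C)CCO | intermediate
16 | (R)-tert-butyl[(5-iodo-3-methylpentyl)oxy]dimethylsilane | C[C@H](CCO[Si](C)(C)C(C)(C)C)CCI | intermediate
17 | 5-(tert-butyldimethylsilyloxy)-3-methylpentyllithium (side-chain alkyllithium) | C[C@H](CCO[Si](C)(C)C(C)(C)C)CC[Li] | intermediate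
18 | (13S)-15-(tert-butyldimethylsilyloxy)labd-7-en-9-ol, C9 epimers | CC(C)(C)[Si](C)(C)OCC[C@@H](C)CCC1(O)C(C)=CC[C@H]2C(C)(C)CCC[C@]12C | intermediate
19 | (13S)-15-(tert-butyldimethylsilyloxy)labd-8-en-7-one | CC(C)(C)[Si](C)(C)OCC[C@@H](C)CCC1=C(C)C(=O)C[C@H]2C(C)(C)CCC[C@]12C | intermediate
20 | lithium C7 enolate (C7=C8, H-9 α) | [Li+].CC(C)(C)[Si](C)(C)OCC[C@@H](C)CC[C@H]1C(C)=C([O-])C[C@H]2C(C)(C)CCC[C@]12C | intermediate
21 | (13S)-15-(tert-butyldimethylsilyloxy)labd-7-en-7-yl trifluoromethanesulfonate | CC(C)(C)[Si](C)(C)OCC[C@@H](C)CC[C@H]1C(C)=C(OS(=O)(=O)C(F)(F)F)C[C@H]2C(C)(C)CCC[C@]12C | intermediate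
22 | (13S)-15-(tert-butyldimethylsilyloxy)labd-7-ene | CC(C)(C)[Si](C)(C)OCC[C@@H](C)CC[C@H]1C(C)=CC[C@H]2C(C)(C)CCC[C@]12C | intermediate
23 | (13S)-15-(tert-butyldimethylsilyloxy)labd-7-en-17-al | CC(C)(C)[Si](C)(C)OCC[C@@H](C)CC[C@H]1C(C=O)=CC[C@H]2C(C)(C)CCC[C@]12C | intermediate
24 | (13S)-15-(tert-butyldimethylsilyloxy)labd-7-en-17-ol | CC(C)(C)[Si](C)(C)OCC[C@@H](C)CC[C@H]1C(CO)=CC[C@H]2C(C)(C)CCC[C@]12C | intermediate
25 | (13S)-labd-7-ene-15,17-diol | OCC[C@@H](C)CC[C@H]1C(CO)=CC[C@H]2C(C)(C)CCC[C@]12C | intermediate
26 | (13S)-labd-7-ene-15,17-diyl diacetate (H-5 α, H-9 α, CH3-10 β) | CC(=O)OCC[C@@H](C)CC[C@H]1C(COC(C)=O)=CC[C@H]2C(C)(C)CCC[C@]12C | target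

**Totals**
Total step count: 18. Longest linear sequence: 14 steps from (R)-carvone (steps 1–7 and 12–18). The side-chain branch takes 4 steps (8–11).

**Steps most likely to fail**

Step 4 (key step).
- Three processes may intervene. Hydrogen-atom or hydride transfer may reach the vinyl ketone before the C4 radical is formed. The C4 radical may be quenched by a second hydrogen atom before ring closure. Radical oligomerisation may occur through the vinyl ketone.
- Fallback: the same C4 radical is produced by reductive epoxide opening with trivalent titanium instead of HAT.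
- Setting out from 7, mCPBA (CH2Cl2, 0 °C) should epoxidise only the electron-rich isopropenyl alkene to the isopropenyl epoxide F1.
- Cp2TiCl, made from Cp2TiCl2 and Zn in THF, opens the epoxide to the β-titanoxy tertiary C4 radical. This radical closes the same C3–C4 bond in the same 6-endo mode. Protonation of the titanium enolate then gives the 4-hydroxymethyl dione F2 (C4 epimers).
- NaBH4 as in step 5 gives the 1β-hydroxy-4-hydroxymethyl enone F3. Excess 1,1′-thiocarbonyldiimidazole gives the bis(imidazolylthiocarbonyl) derivative F4.
- Bu3SnH/AIBN in refluxing toluene removes both C–O bonds. This turns the CH2O carbon into the second C4 methyl group and rejoins the route at 11.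

Step 12.
- Addition to a carbonyl group flanked by quaternary C10 and methyl-bearing C8 may be slow. Deprotonation of the enone at its γ positions (C6, C17) by the alkyllithium may then compete.
- Fallback: C9–C11 is formed by cross-coupling instead of carbonyl addition.
- Setting out from 11, conjugate reduction with LiBH(s-Bu)3 (THF, −78 °C) and trapping of the enolate with PhNTf2 gives the C9 enol triflate F5.
- Alkyllithium 17 is transmetalated with ZnCl2 to the side-chain alkylzinc chloride F6.
- Negishi coupling with PdCl2(dppf) (THF, 50 °C) gives the labd-8-ene silyl ether F7.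
- Allylic oxidation of the ring methylene C7 with CrO3·3,5-dimethylpyrazole (CH2Cl2, −20 °C) rejoins the route at 19.

Step 16.
- Site selectivity between C17, the C9 methine and the C6 methylene may be poor, and over-oxidation may occur.
- Fallback: oxygen is introduced through the alkene and then moved to C17.
- Setting out from 22, mCPBA attacks the α face, away from the C10 methyl group and the β side chain, to give the 7α,8α-epoxide F8.
- Al(Oi-Pr)3 in refluxing toluene isomerises F8, with loss of a C17 proton, to the 8(17)-en-7α-ol F9.
- Rhenium-oxo catalysed 1,3-transposition of the allylic alcohol (Ph3SiOReO3 cat., Et2O, 0 °C) follows. It moves the hydroxyl group to the primary C17 position and forms the more stable endocyclic trisubstituted alkene, rejoining the route at 24.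

**Further compounds**
F1 | step 4 | 6-acryloyl-6-methylcarvone isopropenyl epoxide (epoxide epimers) | C=CC(=O)[C@]1(C)C(=O)C(C)=CC[C@H]1C2(C)CO2
F2 | step 4 | 4-hydroxymethyl-4,8,10-trimethyl-Δ7-octalin-1,9-dione (C4 epimers) | O=C1C(C)=CC[C@H]2C(C)(CO)CCC(=O)[C@]12C
F3 | step 4 | 1β-hydroxy-4-hydroxymethyl-4,8,10-trimethyl-Δ7-octalin-9-one | O=C1C(C)=CC[C@H]2C(C)(CO)CC[C@@H](O)[C@]12C
F4 | step 4 | bis(imidazol-1-ylthiocarbonyl) derivative of F3 | O=C1C(C)=CC[C@H]2C(C)(COC(=S)n3ccnc3)CC[C@@H](OC(=S)n3ccnc3)[C@]12C
F5 | step 12 | 4,4,8,10-tetramethyl-Δ8-octalin-9-yl trifluoromethanesulfonate | FC(F)(F)S(=O)(=O)OC1=C(C)CC[C@H]2C(C)(C)CCC[C@]12C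
F6 | step 12 | 5-(tert-butyldimethylsilyloxy)-3-methylpentylzinc chloride | C[C@H](CCO[Si](C)(C)C(C)(C)C)CC[Zn]Cl
F7 | step 12 | (13S)-15-(tert-butyldimethylsilyloxy)labd-8-ene | CC(C)(C)[Si](C)(C)OCC[C@@H](C)CCC1=C(C)CC[C@H]2C(C)(C)CCC[C@]12C
F8 | step 16 | (13S)-15-(tert-butyldimethylsilyloxy)-7α,8α-epoxylabdane | CC(C)(C)[Si](C)(C)OCC[C@@H](C)CC[C@H]1[C@]3(C)O[C@@H]3C[C@H]2C(C)(C)CCC[C@]12C
F9 | step 16 | (13S)-15-(tert-butyldimethylsilyloxy)labd-8(17)-en-7α-ol | CC(C)(C)[Si](C)(C)OCC[C@@H](C)CC[C@H]1C(=C)[C@H](O)C[C@H]2C(C)(C)CCC[C@]12C
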